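**Retrosynthetic overview**
- Scaposin is released last from its 7,3'-dibenzyl ether by hydrogenolysis of both benzyl ethers.
- Ring C (the pyranone) is cut at C4–C3 and O1–C2, giving a 4-benzyloxy-2,6-dihydroxy-3,5-dimethoxybenzaldehyde (ring A plus C4) and a ring-B aroyl sulfoxonium ylide (C3 and C2).
- Feature: the carbonyl carbon C4 sits on C4a between C5–OH and C8a–O1; because 6-OMe matches 8-OMe across the C4a···C7 axis, these two oxygens are the equivalent hydroxyls of a symmetric aldehyde, whose formyl C–H can serve as an acyl–rhodium nucleophile.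
- The aldehyde comes from syringol (benzyl ether, 4,6-dibromide, double C–Br to C–OH, formylation of the one free carbon); the ylide comes from methyl 3-hydroxy-4,5-dimethoxybenzoate (benzyl ether, then acylation of dimethylsulfoxonium methylide).
- Ring order: rings A and B are bought as benzenes; ring C is the only ring formed, in the key step.

Key step: step 7

Remark: scaposin has no stereocentre or other stereogenic element, so the "single enantiomer" is the achiral compound itself and no stereocontrol is needed.

**Route**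

Step 1
Reactants: 1 2,6-dimethoxyphenol (syringol)
Product: 2 2-(benzyloxy)-1,3-dimethoxybenzene
Conditions: BnBr, K2CO3, DMF, 60 °C
Reagents that add atoms: benzyl bromide, BrCc1ccccc1
Why: Williamson etherification of the acidic phenol is routine and masks the oxygen that becomes O7 with a group removable by hydrogenolysis at the end.

Step 2
Reactants: 2 2-(benzyloxy)-1,3-dimethoxybenzene
Product: 3 3-(benzyloxy)-1,5-dibromo-2,4-dimethoxybenzene
Conditions: NBS (2.2 equiv), MeCN, 0 °C → 40 °C, dark
Reagents that add atoms: N-bromosuccinimide, O=C1CCC(=O)N1Br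
Why: Electrophilic aromatic bromination should go para to each outer methoxy group (C4 and C6), since the central benzyloxy group is twisted out of conjugation and leaves C5 unactivated, so two equivalents of NBS should give the symmetric dibromide.

Step 3
Reactants: 3 3-(benzyloxy)-1,5-dibromo-2,4-dimethoxybenzene
Product: 4 5-(benzyloxy)-4,6-dimethoxybenzene-1,3-diol
Conditions: Pd2(dba)3 (2 mol%), tBuXPhos (8 mol%), KOH (6 equiv), 1,4-dioxane/H2O 1:1, 100 °C, Ar; then 1 M HCl, 0 °C
Reagents that add atoms: potassium hydroxide, [K+].[OH-]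
Why: Palladium-catalysed C–O coupling of aryl bromides with hydroxide (Buchwald-type hydroxylation with a bulky biarylphosphine) should convert both C–Br bonds into phenols in one operation, and the benzyl and methyl ethers are inert to aqueous KOH.

Step 4
Reactants: 4 5-(benzyloxy)-4,6-dimethoxybenzene-1,3-diol
Product: 6 4-(benzyloxy)-2,6-dihydroxy-3,5-dimethoxybenzaldehyde, via aryl iminium chloride 5 (not isolated)
Conditions: POCl3 (1.5 equiv), DMF (3 equiv), MeCN, 0 °C → rt; then H2O, 50 °C
Reagents that add atoms: N,N-dimethylformamide, CN(C)C=O; water, O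
Why: Vilsmeier–Haack formylation attacks the only free ring carbon, which is ortho to both hydroxyls and para to the benzyloxy group as in the formylation of phloroglucinol, and aqueous hydrolysis of the iminium salt releases the aldehyde.

Step 5
Reactants: 7 methyl 3-hydroxy-4,5-dimethoxybenzoate
Product: 8 methyl 3-(benzyloxy)-4,5-dimethoxybenzoate
Conditions: BnBr, K2CO3, DMF, 60 °C
Reagents that add atoms: benzyl bromide, BrCc1ccccc1
Why: Williamson etherification of the single free phenol protects the future 3'-OH with the same group used on ring A, so one final step removes both.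

Step 6
Reactants: 8 methyl 3-(benzyloxy)-4,5-dimethoxybenzoate; 9 trimethylsulfoxonium iodide
Product: 11 1-[3-(benzyloxy)-4,5-dimethoxyphenyl]-2-[dimethyl(oxo)-λ6-sulfanylidene]ethan-1-one, via dimethylsulfoxonium methylide 10 (not isolated)
Conditions: 9 (3 equiv), KOtBu (3 equiv), THF, reflux, 2 h; then 8, THF, reflux
Reagents that add atoms: none
Why: Acyl substitution of the methyl ester by dimethylsulfoxonium methylide (Corey–Chaykovsky-type acylation) gives the β-keto sulfoxonium ylide, which is deprotonated by the released methoxide to a stabilised ylide that does not react further.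

Step 7
Reactants: 6 4-(benzyloxy)-2,6-dihydroxy-3,5-dimethoxybenzaldehyde; 11 1-[3-(benzyloxy)-4,5-dimethoxyphenyl]-2-[dimethyl(oxo)-λ6-sulfanylidene]ethan-1-one
Product: 13 7,3'-di-O-benzylscaposin [7-(benzyloxy)-2-(3-benzyloxy-4,5-dimethoxyphenyl)-5-hydroxy-6,8-dimethoxy-4H-chromen-4-one], via o-hydroxyaryl 1,3-diketone 12 (not isolated)
Conditions: 11 (1.5 equiv), [Cp*RhCl2]2 (5 mol%), AgSbF6 (20 mol%), CsOPiv (30 mol%), PivOH (2 equiv), DCE, 90 °C, N2; then TsOH·H2O (20 mol%), 80 °C
Reagents that add atoms: none
Why: Cp*Rh(III) binds one phenoxide of 6 and cleaves the formyl C–H by pivalate-assisted concerted metalation–deprotonation to a five-membered acyl rhodacycle; ylide 11 then coordinates through carbon, loses DMSO to give a rhodium carbene, and migratory insertion of the acyl group forms C4–C3, after which protonation frees diketone 12. The closest known reaction is the Rh(III)-catalysed annulation of salicylaldehydes with aroyl sulfoxonium ylides to flavones, applied here to a fully substituted 2,6-dihydroxybenzaldehyde. Ring C closes by 6-exo-trig addition of the ortho hydroxyl to the aroyl carbonyl (O1–C2), followed by acid-catalysed loss of water from the hemiketal. No stereocentre is formed. The step needs formyl C–H activation and carbene insertion to outrun decarbonylation, and closure to the six-membered ring: ring A has no aryl C–H to compete, a hydroxyl lies syn to the formyl hydrogen in either rotamer, and the phenoxide chelate holds the acyl–rhodium beside the carbene. Because the two hydroxyls are equivalent, either one directs and closes to the same product while the other becomes the hydrogen-bonded C5–OH, and only attack at the aroyl carbonyl gives a pyranone.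

Step 8
Reactants: 13 7,3'-di-O-benzylscaposin
Product: 14 scaposin (5,7-dihydroxy-2-(3-hydroxy-4,5-dimethoxyphenyl)-6,8-dimethoxy-4H-chromen-4-one)
Conditions: H2 (1 atm), 10% Pd/C, EtOAc/MeOH 1:1, rt
Reagents that add atoms: none
Why: Hydrogenolysis of the two aryl benzyl ethers over palladium on carbon should free O7–H and O3'–H, while the flavone C2=C3 bond (a vinylogous ester) and the methyl ethers are untouched at 1 atm.

**Compound list**
1 | 2,6-dimethoxyphenol (syringol) | COc1cccc(OC)c1O | starting material
2 | 2-(benzyloxy)-1,3-dimethoxybenzene | COc1cccc(OC)c1OCc1ccccc1 | intermediate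
3 | 3-(benzyloxy)-1,5-dibromo-2,4-dimethoxybenzene | COc1c(Br)cc(Br)c(OC)c1OCc1ccccc1 | intermediate
4 | 5-(benzyloxy)-4,6-dimethoxybenzene-1,3-diol | COc1c(O)cc(O)c(OC)c1OCc1ccccc1 | intermediate
5 | N-{[4-(benzyloxy)-2,6-dihydroxy-3,5-dimethoxyphenyl]methylidene}-N-methylmethanaminium chloride (not isolated) | C[N+](C)=Cc1c(O)c(OC)c(OCc2ccccc2)c(OC)c1O.[Cl-] | intermediate
6 | 4-(benzyloxy)-2,6-dihydroxy-3,5-dimethoxybenzaldehyde | O=Cc1c(O)c(OC)c(OCc2ccccc2)c(OC)c1O | intermediate
7 | methyl 3-hydroxy-4,5-dimethoxybenzoate | COC(=O)c1cc(O)c(OC)c(OC)c1 | starting material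
8 | methyl 3-(benzyloxy)-4,5-dimethoxybenzoate | COC(=O)c1cc(OCc2ccccc2)c(OC)c(OC)c1 | intermediate
9 | trimethylsulfoxonium iodide | C[S+](C)(C)=O.[I-] | starting material
10 | dimethylsulfoxonium methylide (not isolated) | C=S(C)(C)=O | intermediate
11 | 1-[3-(benzyloxy)-4,5-dimethoxyphenyl]-2-[dimethyl(oxo)-λ6-sulfanylidene]ethan-1-one | COc1cc(C(=O)C=S(C)(C)=O)cc(OCc2ccccc2)c1OC | intermediate
12 | 1-[4-(benzyloxy)-2,6-dihydroxy-3,5-dimethoxyphenyl]-3-[3-(benzyloxy)-4,5-dimethoxyphenyl]propane-1,3-dione (not isolated) | COc1cc(C(=O)CC(=O)c2c(O)c(OC)c(OCc3ccccc3)c(OC)c2O)cc(OCc2ccccc2)c1OC | intermediate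
13 | 7,3'-di-O-benzylscaposin | COc1cc(-c2cc(=O)c3c(O)c(OC)c(OCc4ccccc4)c(OC)c3o2)cc(OCc2ccccc2)c1OC | intermediate
14 | scaposin | COc1cc(-c2cc(=O)c3c(O)c(OC)c(O)c(OC)c3o2)cc(O)c1OC | target

**Count**
Total steps: 8. Longest linear sequence: 6 steps (steps 1, 2, 3, 4, 7, 8).

**Steps most likely to fail**

1. Step 7. Acyl–rhodium formation may be slow on the doubly ortho-substituted, electron-rich aldehyde. The ylide may also be consumed first, by O–H insertion into the phenols or by ortho C–H activation of its own aroyl ring, and the flavone's 5-OH/4-C=O chelate may hold the catalyst.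
Fallback: this sets out from resorcinol 4 and ester 8 and returns at diketone 12, which is closed to 13. Houben–Hoesch acetylation of 4 (MeCN, ZnCl2, HCl gas, Et2O, 0 °C) should give the ketiminium chloride F1, hydrolysed in warm water to 1-[4-(benzyloxy)-2,6-dihydroxy-3,5-dimethoxyphenyl]ethan-1-one F2. Ester 8 is saponified (LiOH, THF/H2O) to 3-(benzyloxy)-4,5-dimethoxybenzoic acid F3 and converted with oxalyl chloride and catalytic DMF into 3-(benzyloxy)-4,5-dimethoxybenzoyl chloride F4. The lithium polyanion of F2 (LiHMDS, 4 equiv, THF, −78 °C) is C-acylated by F4 to give 12 (Baker–Venkataraman-type diketone route), and TsOH in toluene at 80 °C should cyclodehydrate 12 to 13.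

2. Step 3. The second C–Br bond may be reduced instead of hydroxylated, and the electron-rich resorcinol dianion may be oxidised in hot base.
Fallback: this sets out from dibromide 3 and returns at 4. Miyaura diborylation (B2pin2, Pd(dppf)Cl2, KOAc, dioxane, 90 °C) should give 2,2'-[5-(benzyloxy)-4,6-dimethoxy-1,3-phenylene]bis(4,4,5,5-tetramethyl-1,3,2-dioxaborolane) F5, which is oxidised cold (NaOH, H2O2, THF, 0 °C) to 4, so the free resorcinol never sees hot base.

3. Step 4. The Vilsmeier reagent may attack a phenol oxygen, or substitution at the carbon flanked by two hydroxyls may stall, while the air-sensitive resorcinol degrades.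
Fallback: this sets out from 4 and returns at 6. Protection with MOMCl and iPr2NEt in CH2Cl2 should give 3-(benzyloxy)-2,4-dimethoxy-1,5-bis(methoxymethoxy)benzene F6. Directed ortho-lithiation between the two MOM ethers (n-BuLi, THF, 0 °C) and a DMF quench give 4-(benzyloxy)-3,5-dimethoxy-2,6-bis(methoxymethoxy)benzaldehyde F7, and HCl in MeOH at 40 °C removes the MOM groups to give 6.

**Further compounds**
F1 | step 7 | 1-[4-(benzyloxy)-2,6-dihydroxy-3,5-dimethoxyphenyl]ethan-1-iminium chloride | CC(=[NH2+])c1c(O)c(OC)c(OCc2ccccc2)c(OC)c1O.[Cl-]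
F2 | step 7 | 1-[4-(benzyloxy)-2,6-dihydroxy-3,5-dimethoxyphenyl]ethan-1-one | CC(=O)c1c(O)c(OC)c(OCc2ccccc2)c(OC)c1O
F3 | step 7 | 3-(benzyloxy)-4,5-dimethoxybenzoic acid | COc1cc(C(=O)O)cc(OCc2ccccc2)c1OC
F4 | step 7 | 3-(benzyloxy)-4,5-dimethoxybenzoyl chloride | COc1cc(C(Cl)=O)cc(OCc2ccccc2)c1OC
F5 | step 3 | 2,2'-[5-(benzyloxy)-4,6-dimethoxy-1,3-phenylene]bis(4,4,5,5-tetramethyl-1,3,2-dioxaborolane) | COc1c(B2OC(C)(C)C(C)(C)O2)cc(B2OC(C)(C)C(C)(C)O2)c(OC)c1OCc1ccccc1
F6 | step 4 | 3-(benzyloxy)-2,4-dimethoxy-1,5-bis(methoxymethoxy)benzene | COCOc1cc(OCOC)c(OC)c(OCc2ccccc2)c1OC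
F7 | step 4 | 4-(benzyloxy)-3,5-dimethoxy-2,6-bis(methoxymethoxy)benzaldehyde | COCOc1c(C=O)c(OCOC)c(OC)c(OCc2ccccc2)c1OC
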